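## Retrosynthetic overview

1. Feature (aurone numbering; ring A = benzo ring, ring C = furanone ring, ring B = catechol ring, primes for the second half). Across each tetrasubstituted C2=Cα bond, O1 of ring C and ring B on Cα are trans, and C3 is trans to Cα'. This is what an anti addition of oxygen and aryl to an alkyne leaves behind, and Cα–Cα' is the central σ bond of a 1,3-diyne.
2. Disconnections: the six aryl O–CH3 bonds go last (BBr3). Before that, both O1–C2 and both Cα–ring B bonds are cut in one operation, back to a 1,6-bis(2-hydroxy-4-methoxyphenyl)hexa-2,4-diyne and 4-iodoveratrole (twofold palladium-catalysed anti-oxyarylation).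
3. Oxidation level: C3 and C3' pass through the cascade as carbinols. A ynone would draw the phenoxide to Cα (6-endo, chromone) and would cyclise under base with no palladium involved. MnO2 in the same flask then sets the two ketones.
4. The diyne tetraol comes from dilithiobutadiyne and two O-silylated 2-hydroxy-4-methoxybenzaldehydes, followed by fluoride.
5. Ring order: rings A, A', B and B' are bought. Ring C closes first and ring C' second, both in the key step.

Key step: step 4

Assumption: the twisted Cα–Cα' axis of the 2,3-diaryl-1,3-diene is not a defined stereoelement of the target and is left uncontrolled, and the carbinol centres of all intermediates are carried as a dl/meso mixture because the oxidation erases them.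

## Route

Step 1
Reactants: 1 2-hydroxy-4-methoxybenzaldehyde
Product: 2 2-(tert-butyldimethylsilyloxy)-4-methoxybenzaldehyde
Conditions: TBSCl, imidazole, DMF, rt
Reagents that add atoms: tert-butyldimethylsilyl chloride (TBSCl), CC(C)(C)[Si](C)(C)Cl
Why: Standard imidazole-promoted silylation of a phenol; it removes the acidic proton that would quench the acetylide, and the group later leaves with fluoride under near-neutral conditions that the acid-labile carbinols tolerate.

Step 2
Reactants: 3 1,4-bis(trimethylsilyl)buta-1,3-diyne; 2 2-(tert-butyldimethylsilyloxy)-4-methoxybenzaldehyde (two equivalents)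
Product: 5 1,6-bis[2-(tert-butyldimethylsilyloxy)-4-methoxyphenyl]hexa-2,4-diyne-1,6-diol (dl/meso mixture), via 1,4-dilithiobuta-1,3-diyne 4 (not isolated)
Conditions: 3, MeLi·LiBr (2.05 equiv), THF, 0 °C to rt; then 2 (2.0 equiv), −78 to −30 °C; sat. aq NH4Cl at −30 °C
Reagents that add atoms: none
Why: Twofold C–Si cleavage by MeLi gives the dilithium acetylide, which adds 1,2 to two aldehydes (acetylide addition to an aldehyde); the two carbinol centres form without control and are erased in step 4, and the cold quench limits O-to-O silyl migration, which would be harmless anyway because step 3 removes all silicon.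

Step 3
Reactants: 5 1,6-bis[2-(tert-butyldimethylsilyloxy)-4-methoxyphenyl]hexa-2,4-diyne-1,6-diol
Product: 6 1,6-bis(2-hydroxy-4-methoxyphenyl)hexa-2,4-diyne-1,6-diol (dl/meso mixture)
Conditions: TBAF (2.4 equiv), AcOH (2.4 equiv), THF, 0 °C; neutral work-up, used without delay
Reagents that add atoms: none
Why: Fluoride cleaves aryl silyl ethers rapidly at 0 °C, and the acetic acid buffer keeps the freed phenols protonated, so that neither premature cyclisation onto the diyne nor ortho-quinone methide formation from the doubly activated carbinols is triggered.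

Step 4
Reactants: 6 1,6-bis(2-hydroxy-4-methoxyphenyl)hexa-2,4-diyne-1,6-diol; 7 4-iodo-1,2-dimethoxybenzene (two equivalents incorporated)
Product: 10 (2Z,2'Z)-2,2'-[1,2-bis(3,4-dimethoxyphenyl)ethane-1,2-diylidene]bis(6-methoxybenzofuran-3(2H)-one) [each ring B trans to O1], via mono-cyclised enyne carbinol 8 (not isolated), via bis-cyclised dicarbinol 9 (not isolated)
Conditions: Pd(PPh3)4 (10 mol %), 7 (4 equiv), K2CO3 (5 equiv), degassed MeCN, 60 °C, slow addition of 6, dark; then rt, activated MnO2 (excess), same flask
Reagents that add atoms: none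
Why: Proposed new method: 7 adds oxidatively to zerovalent palladium to give ArPdI (divalent palladium), which binds one alkyne of 6; the neighbouring phenoxide attacks the outer diyne carbon C2 on the face away from the metal, reductive elimination from the resulting vinyl(aryl)palladium makes the Cα–aryl bond and frees enyne 8, and the second alkyne runs through the same cycle to give 9. The closest known reaction type is the anti-oxypalladation/reductive-elimination domino of alkynes that carry a pendant O–H nucleophile (alkynoic acids, alkynols, ortho-alkynylphenols) with aryl iodides, backed by the known 5-exo-dig cycloisomerisation of 2-(1-hydroxyalk-2-ynyl)phenols under divalent palladium or monovalent gold; the twofold run on a conjugated diyne in this exo mode has not been shown. Ring C and ring C' each close 5-exo-dig through O1–C2 bond formation. No stereocentre is made; each alkene geometry follows from the anti addition, which leaves O1 trans to the incoming aryl group and C3 trans to Cα'. The step needs 5-exo over 6-endo closure and aryl transfer over protonation: with C3 as a carbinol no carbonyl polarises Cα, the alkynyl neighbour acts as an acceptor that sends the nucleophile to the outer carbon and the metal to the inner one, and slow addition of 6 to preformed ArPdI with excess 7 keeps free phenoxide scarce. The bis(allylic, benzylic) carbinol 9 ionises too easily to be isolated, so MnO2 is added to the still basic suspension, an oxidation known for 2-benzylidene-2,3-dihydrobenzofuran-3-ols on the way to aurones.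

Step 5
Reactants: 10 hexa-O-methyl derivative of the target
Product: 11 (2Z,2'Z)-2,2'-[1,2-bis(3,4-dihydroxyphenyl)ethane-1,2-diylidene]bis(6-hydroxybenzofuran-3(2H)-one)
Conditions: BBr3 (12 equiv), CH2Cl2, −78 °C to rt, dark, argon; then water, 0 °C
Reagents that add atoms: none
Why: Boron tribromide cleavage of aryl methyl ethers is the standard passage from methoxyaurones to hydroxyaurones; the benzofuranone core offers BBr3 no other point of attack, and the cold start and exclusion of light limit rotation about the Lewis-acid-complexed push–pull C2=Cα bonds.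

## Compound list

1 | 2-hydroxy-4-methoxybenzaldehyde | COc1ccc(C=O)c(O)c1 | starting material
2 | 2-(tert-butyldimethylsilyloxy)-4-methoxybenzaldehyde | COc1ccc(C=O)c(O[Si](C)(C)C(C)(C)C)c1 | intermediate
3 | 1,4-bis(trimethylsilyl)buta-1,3-diyne | C[Si](C)(C)C#CC#C[Si](C)(C)C | starting material
4 | 1,4-dilithiobuta-1,3-diyne (not isolated) | [Li]C#CC#C[Li] | intermediate
5 | 1,6-bis[2-(tert-butyldimethylsilyloxy)-4-methoxyphenyl]hexa-2,4-diyne-1,6-diol (dl/meso) | COc1ccc(C(O)C#CC#CC(O)c2ccc(OC)cc2O[Si](C)(C)C(C)(C)C)c(O[Si](C)(C)C(C)(C)C)c1 | intermediate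
6 | 1,6-bis(2-hydroxy-4-methoxyphenyl)hexa-2,4-diyne-1,6-diol (dl/meso) | COc1ccc(C(O)C#CC#CC(O)c2ccc(OC)cc2O)c(O)c1 | intermediate
7 | 4-iodo-1,2-dimethoxybenzene (4-iodoveratrole) | COc1ccc(I)cc1OC | starting material
8 | (Z)-2-[1-(3,4-dimethoxyphenyl)-4-hydroxy-4-(2-hydroxy-4-methoxyphenyl)but-2-yn-1-ylidene]-6-methoxy-2,3-dihydrobenzofuran-3-ol (aryl trans to O1; carbinol centres unassigned; not isolated) | OC1/C(=C(/C#CC(O)c2ccc(OC)cc2O)c2ccc(OC)c(OC)c2)Oc2cc(OC)ccc21 | intermediate
9 | (2Z,2'Z)-2,2'-[1,2-bis(3,4-dimethoxyphenyl)ethane-1,2-diylidene]bis(6-methoxy-2,3-dihydrobenzofuran-3-ol) (carbinol centres unassigned; not isolated) | OC1/C(=C(/C(=C2\Oc3cc(OC)ccc3C2O)c2ccc(OC)c(OC)c2)c2ccc(OC)c(OC)c2)Oc2cc(OC)ccc21 | intermediate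
10 | (2Z,2'Z)-2,2'-[1,2-bis(3,4-dimethoxyphenyl)ethane-1,2-diylidene]bis(6-methoxybenzofuran-3(2H)-one) | O=C1/C(=C(/C(=C2\Oc3cc(OC)ccc3C2=O)c2ccc(OC)c(OC)c2)c2ccc(OC)c(OC)c2)Oc2cc(OC)ccc21 | intermediate
11 | (2Z,2'Z)-2,2'-[1,2-bis(3,4-dihydroxyphenyl)ethane-1,2-diylidene]bis(6-hydroxybenzofuran-3(2H)-one) | O=C1/C(=C(/C(=C2\Oc3cc(O)ccc3C2=O)c2ccc(O)c(O)c2)c2ccc(O)c(O)c2)Oc2cc(O)ccc21 | target

## Step count and risks

Total step count: 5. Longest linear sequence: 5 (1 → 2 → 5 → 6 → 10 → 11); 3 and 7 enter as purchased partners.

**1. Step 4 (Proposed new method).**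
- What may go wrong:
  - cyclisation with protonation in place of aryl transfer;
  - 6-endo closure or stalling at the second, more crowded alkyne;
  - syn-carbopalladation competing with the anti pathway;
  - ionisation of the carbinols before the oxidant acts.
- Fallback (known chemistry; oxygen and carbon are delivered in separate operations): it sets out from 6. Twofold 5-exo-dig anti-iodoetherification (I2, NaHCO3, MeCN, 0 °C) should give (E,E)-2,2'-(1,2-diiodoethane-1,2-diylidene)bis(6-methoxy-2,3-dihydrobenzofuran-3-ol) F1. Here iodine rather than an electron-rich arene sits on Cα, so the carbinols are much less prone to ionise. MnO2 in CH2Cl2 should then give (E,E)-2,2'-(1,2-diiodoethane-1,2-diylidene)bis(6-methoxybenzofuran-3(2H)-one) F2. A twofold Suzuki–Miyaura coupling with 3,4-dimethoxyphenylboronic acid (Pd(dppf)Cl2, K3PO4, dioxane–water, 60 °C) replaces each iodine with retention of geometry; twofold cross-coupling of 2,3-dihalo-1,3-dienes is a known reaction type. Ring B therefore ends trans to O1, and the route is rejoined at 10.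

**2. Step 5.**
- What may go wrong:
  - incomplete cleavage of the six ethers;
  - rotation about C2=Cα in the Lewis acid complex, with loss of alkene geometry;
  - air oxidation of the catechols during work-up.
- Fallback (the methyl ethers are exchanged for acetal protecting groups before the assembly, so the last step needs no Lewis acid): it sets out from 7 and 3.
  - BBr3 in CH2Cl2 converts 7 into 4-iodobenzene-1,2-diol F3, a demethylation on a simple arene with nothing to isomerise. MOMCl/i-Pr2NEt then gives 4-iodo-1,2-bis(methoxymethoxy)benzene F4.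
  - Commercial 2-hydroxy-4-(methoxymethoxy)benzaldehyde F5 is silylated as in step 1 to 2-(tert-butyldimethylsilyloxy)-4-(methoxymethoxy)benzaldehyde F6.
  - Two equivalents of F6 take up 4, made from 3 as in step 2, to give 1,6-bis[2-(tert-butyldimethylsilyloxy)-4-(methoxymethoxy)phenyl]hexa-2,4-diyne-1,6-diol F7.
  - Buffered TBAF gives 1,6-bis[2-hydroxy-4-(methoxymethoxy)phenyl]hexa-2,4-diyne-1,6-diol F8.
  - The cascade of step 4 with F4 should pass through the mono-cyclised MOM enyne carbinol F9 and the bis-cyclised MOM dicarbinol F10. After MnO2 in the same flask it should give the hexa-O-(methoxymethyl) derivative F11 of the target.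
  - Acetal exchange with dilute HCl in MeOH at 40 °C frees all six phenols, and the route is rejoined at 11.

**3. Step 2.**
- What may go wrong:
  - incomplete second desilylation, so that only one diyne terminus is metalated;
  - poor solubility of the dianion and arrest after one addition;
  - silyl migration followed by loss of silanolate on warming.
- Fallback (the central sp–sp bond is made by dimerisation instead of being bought): it sets out from 2. Ethynylmagnesium bromide in THF at 0 °C should give 1-[2-(tert-butyldimethylsilyloxy)-4-methoxyphenyl]prop-2-yn-1-ol F12. Glaser–Hay oxidative homocoupling (CuCl, TMEDA, air, acetone, rt) joins two such units, and the route is rejoined at 5.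

## Further compounds

F1 | step 4 | (E,E)-2,2'-(1,2-diiodoethane-1,2-diylidene)bis(6-methoxy-2,3-dihydrobenzofuran-3-ol) | OC1/C(=C(/C(=C2\Oc3cc(OC)ccc3C2O)I)I)Oc2cc(OC)ccc21
F2 | step 4 | (E,E)-2,2'-(1,2-diiodoethane-1,2-diylidene)bis(6-methoxybenzofuran-3(2H)-one) | O=C1/C(=C(/C(=C2\Oc3cc(OC)ccc3C2=O)I)I)Oc2cc(OC)ccc21
F3 | step 5 | 4-iodobenzene-1,2-diol | Oc1ccc(I)cc1O
F4 | step 5 | 4-iodo-1,2-bis(methoxymethoxy)benzene | COCOc1ccc(I)cc1OCOC
F5 | step 5 | 2-hydroxy-4-(methoxymethoxy)benzaldehyde | COCOc1ccc(C=O)c(O)c1
F6 | step 5 | 2-(tert-butyldimethylsilyloxy)-4-(methoxymethoxy)benzaldehyde | COCOc1ccc(C=O)c(O[Si](C)(C)C(C)(C)C)c1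
F7 | step 5 | 1,6-bis[2-(tert-butyldimethylsilyloxy)-4-(methoxymethoxy)phenyl]hexa-2,4-diyne-1,6-diol | COCOc1ccc(C(O)C#CC#CC(O)c2ccc(OCOC)cc2O[Si](C)(C)C(C)(C)C)c(O[Si](C)(C)C(C)(C)C)c1
F8 | step 5 | 1,6-bis[2-hydroxy-4-(methoxymethoxy)phenyl]hexa-2,4-diyne-1,6-diol | COCOc1ccc(C(O)C#CC#CC(O)c2ccc(OCOC)cc2O)c(O)c1
F9 | step 5 | mono-cyclised MOM enyne carbinol (Z, aryl trans to O1) | OC1/C(=C(/C#CC(O)c2ccc(OCOC)cc2O)c2ccc(OCOC)c(OCOC)c2)Oc2cc(OCOC)ccc21
F10 | step 5 | bis-cyclised MOM dicarbinol (Z,Z) | OC1/C(=C(/C(=C2\Oc3cc(OCOC)ccc3C2O)c2ccc(OCOC)c(OCOC)c2)c2ccc(OCOC)c(OCOC)c2)Oc2cc(OCOC)ccc21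
F11 | step 5 | hexa-O-(methoxymethyl) derivative of the target (Z,Z) | O=C1/C(=C(/C(=C2\Oc3cc(OCOC)ccc3C2=O)c2ccc(OCOC)c(OCOC)c2)c2ccc(OCOC)c(OCOC)c2)Oc2cc(OCOC)ccc21
F12 | step 2 | 1-[2-(tert-butyldimethylsilyloxy)-4-methoxyphenyl]prop-2-yn-1-ol | COc1ccc(C(O)C#C)c(O[Si](C)(C)C(C)(C)C)c1
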